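**Retrosynthetic overview**
1. Last bond: C(sp2)–C(sp2) Negishi coupling in the 4E,6E-diene, joining an alkenylzinc (from hydrozirconation of a bis-furan 2-alkyne) to an (E)-iodovinyl (E)-ylidenebutenolide.
2. Butenolide (east fragment, formed second): oxidised-tail logic, (2Z,4E)-dienoate → 4,5-epoxide → 5-exo lactonisation with inversion → anti-dehydration, which fixes the (E)-enol-lactone geometry. The methyl-bearing stereocentre comes from (R)-citronellal.
3. Both furans (west fragment, formed first and together): twofold singlet-oxygen [4+2] on an acyclic skipped tetraene → bis-endoperoxide → double Kornblum–DeLaMare rearrangement/dehydration.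
4. Tetraene: myrcene-derived C7 dienal + C7 alkenyl Grignard, then Pd-catalysed elimination. East dienoate: Takai olefination, oxidative cleavage, dehydrogenation and Ando olefination of citronellal.
5. Ring order: 3-furyl and 2,4-furyl rings simultaneously (step 5), butenolide (step 10), fragment union (step 12).

Assumption: commercial (R)-(+)-citronellal of ≥97% ee is used; its stereocentre is carried through unchanged, so the ee of the target equals that of this starting material.

**Route**

Step 1
Reactants: 1 3-bromoprop-1-yne (propargyl bromide); 2 2,3-dibromoprop-1-ene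
Product: 5 2-bromohept-1-en-5-yne, via 1,3-dilithiopropyne 3 (not isolated), via lithium 5-bromohex-5-en-1-yn-1-ide 4 (not isolated)
Conditions: n-BuLi (2 equiv), TMEDA, Et2O, −78 °C; add 2, −78 → −20 °C; then MeI, THF/DMPU, 0 °C → rt
Reagents that add atoms: iodomethane, CI
Why: Propargyl-dianion alkylation: 1,3-dilithiopropyne (Br/Li exchange, then deprotonation) is alkylated at its sp3 carbon by the allylic bromide (SN2) and the remaining acetylide is then C-methylated, giving the 2-alkyne free of allene isomers.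

Step 2
Reactants: 6 myrcene (7-methyl-3-methylideneocta-1,6-diene)
Product: 8 4-methylidenehex-5-enal, via myrcene 6,7-ozonide 7 (not isolated)
Conditions: O3 (1.0 equiv, Sudan Red end-point), CH2Cl2, −78 °C; then Me2S, −78 °C → rt
Reagents that add atoms: ozone, O=[O+][O-]
Why: Chemoselective ozonolysis, because the electron-rich trisubstituted alkene takes up one equivalent of ozone much faster than the conjugated diene, and reductive work-up releases the aldehyde.

Step 3
Reactants: 5 2-bromohept-1-en-5-yne; 8 4-methylidenehex-5-enal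
Product: 11 methyl 3,7-dimethylidenedodec-1-en-10-yn-6-yl carbonate, via hept-1-en-5-yn-2-ylmagnesium bromide 9 (not isolated), via bromomagnesium 3,7-dimethylidenedodec-1-en-10-yn-6-olate 10 (not isolated)
Conditions: Mg, THF, 40 °C; add 8, −78 → 0 °C; then ClCO2Me, 0 °C → rt
Reagents that add atoms: methyl chloroformate, COC(=O)Cl
Why: Grignard 1,2-addition to the aldehyde followed by in-situ O-acylation of the alkoxide; the carbinol centre is racemic but is destroyed in step 4.

Step 4
Reactants: 11 methyl 3,7-dimethylidenedodec-1-en-10-yn-6-yl carbonate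
Product: 12 (5E)-3,7-dimethylidenedodeca-1,5-dien-10-yne
Conditions: Pd(OAc)2 (5 mol %), PBu3 (5 mol %), dioxane, 100 °C
Reagents that add atoms: none
Why: Tsuji Pd(0)-catalysed decarboxylative elimination of an allylic carbonate, in which the π-allyl complex can lose a β-hydrogen only from C-5 and so gives the single (E)-1,3-diene regioisomer.

Step 5
Reactants: 12 (5E)-3,7-dimethylidenedodeca-1,5-dien-10-yne
Product: 15 2-(furan-3-ylmethyl)-4-(pent-3-yn-1-yl)furan, via bis-endoperoxide 13 (not isolated), via bis(γ-hydroxy-enal) 14 (not isolated)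
Conditions: O2, TPP (1 mol %), hν (white LED), CH2Cl2, −20 °C; then Et3N, 0 °C → rt; then TsOH·H2O (10 mol %), rt
Reagents that add atoms: dioxygen (as singlet oxygen), O=O
Why: Twofold singlet-oxygen [4+2] cycloaddition on the two s-cis-accessible 1,3-dienes (alkyne inert, no furan present while 1O2 is generated), then double Kornblum–DeLaMare rearrangement to the (Z)-γ-hydroxy-enals and acid cyclodehydration, the known diene → endoperoxide → furan sequence run at both sites in one pot.

Step 6
Reactants: 16 (R)-citronellal [(3R)-3,7-dimethyloct-6-enal]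
Product: 17 (1E,4R)-1-iodo-4,8-dimethylnona-1,7-diene
Conditions: CrCl2 (6 equiv), CHI3 (2 equiv), dioxane/THF 6:1, 0 °C → rt
Reagents that add atoms: iodoform, IC(I)I
Why: Takai olefination (gem-dichromium carbenoid) converts the aldehyde into the (E)-vinyl iodide without touching the β-stereocentre or the trisubstituted alkene.

Step 7
Reactants: 17 (1E,4R)-1-iodo-4,8-dimethylnona-1,7-diene
Product: 19 (4R,6E)-7-iodo-4-methylhept-6-enal, via vicinal diol 18 (not isolated)
Conditions: OsO4 (2 mol %), NaIO4 (4 equiv), 2,6-lutidine, dioxane/H2O 3:1, rt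
Reagents that add atoms: osmium tetroxide, O=[Os](=O)(=O)=O (catalytic oxygen carrier); sodium periodate, [Na+].[O-]I(=O)(=O)=O (terminal oxidant that reloads osmium)
Why: Lemieux–Johnson cleavage, in which OsO4 dihydroxylates the electron-rich trisubstituted alkene in preference to the deactivated iodoalkene and periodate cleaves the diol.

Step 8
Reactants: 19 (4R,6E)-7-iodo-4-methylhept-6-enal
Product: 20 (2E,4S,6E)-7-iodo-4-methylhepta-2,6-dienal
Conditions: IBX (1.5 equiv), DMSO/fluorobenzene, 70 °C
Reagents that add atoms: none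
Why: IBX-mediated α,β-dehydrogenation of the aldehyde through its enol gives the (E)-enal, with limited oxidant preventing further dehydrogenation through the γ-C–H (the descriptor changes from R to S by CIP priority only).

Step 9
Reactants: 20 (2E,4S,6E)-7-iodo-4-methylhepta-2,6-dienal; 21 ethyl 2-(diphenoxyphosphoryl)propanoate
Product: 22 ethyl (2Z,4E,6S,8E)-9-iodo-2,6-dimethylnona-2,4,8-trienoate
Conditions: NaH, THF, −78 → 0 °C
Reagents that add atoms: none
Why: Ando Z-selective Horner–Wadsworth–Emmons olefination, where the diaryl phosphonate collapses fast and irreversibly through the syn-oxaphosphetane to the (2Z)-trisubstituted enoate while the 4E bond is retained.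

Step 10
Reactants: 22 ethyl (2Z,4E,6S,8E)-9-iodo-2,6-dimethylnona-2,4,8-trienoate
Product: 24 (5S)-5-[(1R,2S,4E)-1-hydroxy-5-iodo-2-methylpent-4-en-1-yl]-3-methylfuran-2(5H)-one, via trans-epoxy ester 23 (not isolated)
Conditions: mCPBA (1.2 equiv), NaHCO3, CH2Cl2, 0 °C → rt; then CSA (20 mol %), wet CH2Cl2, rt
Reagents that add atoms: 3-chloroperoxybenzoic acid (mCPBA), OOC(=O)c1cccc(Cl)c1; water, O
Why: Peracid epoxidation of the more electron-rich γ,δ-alkene, then acid-triggered 5-exo epoxide-opening lactonisation by the cis ester carbonyl with inversion at the allylic carbon, so ring oxygen and hydroxyl are anti-added across the former 4E bond (both epoxide faces give this same relative configuration, so 24 is a pair of diastereomers that converge in step 11).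

Step 11
Reactants: 24 (5S)-5-[(1R,2S,4E)-1-hydroxy-5-iodo-2-methylpent-4-en-1-yl]-3-methylfuran-2(5H)-one
Product: 25 (5E)-5-[(2S,4E)-5-iodo-2-methylpent-4-en-1-ylidene]-3-methylfuran-2(5H)-one
Conditions: PPh3 (1.5 equiv), DIAD (1.5 equiv), THF, −20 °C → rt, dark
Reagents that add atoms: none
Why: Mitsunobu-type dehydration, in which the alkoxyphosphonium departs in an anti-periplanar E2 with the acidic γ-hydrogen, so the anti-adduct gives stereospecifically the kinetically set (E)-ylidene (side chain cis to C-4).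

Step 12
Reactants: 15 2-(furan-3-ylmethyl)-4-(pent-3-yn-1-yl)furan; 25 (5E)-5-[(2S,4E)-5-iodo-2-methylpent-4-en-1-ylidene]-3-methylfuran-2(5H)-one
Product: 28 (5E)-5-[(2S,4E,6E)-9-[5-(furan-3-ylmethyl)furan-3-yl]-2,6-dimethylnona-4,6-dien-1-ylidene]-3-methylfuran-2(5H)-one (CNP0138823.1), via alkenylzirconocene chloride 26 (not isolated), via alkenylzinc chloride 27 (not isolated)
Conditions: 15 (1.3 equiv), Cp2Zr(H)Cl (2 equiv), THF, 50 °C; ZnCl2, 0 °C; then 25, Pd(PPh3)4 (5 mol %), THF, rt, dark
Reagents that add atoms: none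
Why: Syn-hydrozirconation (Zr equilibrates to the less hindered methyl-bearing carbon), Zr→Zn transmetalation and Negishi coupling with retention at both sp2 carbons give the 4E,6E-diene under neutral conditions that spare the base-sensitive butenolide and its allylic stereocentre.

**Compound list**
1 | 3-bromoprop-1-yne (propargyl bromide) | C#CCBr | starting material
2 | 2,3-dibromoprop-1-ene | C=C(Br)CBr | starting material
3 | 1,3-dilithiopropyne | [Li]CC#C[Li] | intermediate (not isolated)
4 | lithium 5-bromohex-5-en-1-yn-1-ide | [Li]C#CCCC(Br)=C | intermediate (not isolated)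
5 | 2-bromohept-1-en-5-yne | CC#CCCC(Br)=C | intermediate
6 | myrcene (7-methyl-3-methylideneocta-1,6-diene) | CC(C)=CCCC(=C)C=C | starting material
7 | 3,3-dimethyl-5-(3-methylidenepent-4-en-1-yl)-1,2,4-trioxolane (myrcene 6,7-ozonide) | CC1(C)OOC(CCC(=C)C=C)O1 | intermediate (not isolated)
8 | 4-methylidenehex-5-enal | C=CC(=C)CCC=O | intermediate
9 | hept-1-en-5-yn-2-ylmagnesium bromide | CC#CCCC(=C)[Mg]Br | intermediate (not isolated)
10 | bromomagnesium 3,7-dimethylidenedodec-1-en-10-yn-6-olate | C=CC(=C)CCC(O[Mg]Br)C(=C)CCC#CC | intermediate (not isolated)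
11 | methyl 3,7-dimethylidenedodec-1-en-10-yn-6-yl carbonate (racemic) | C=CC(=C)CCC(OC(=O)OC)C(=C)CCC#CC | intermediate
12 | (5E)-3,7-dimethylidenedodeca-1,5-dien-10-yne | C=CC(=C)C/C=C/C(=C)CCC#CC | intermediate
13 | 3-[(3,6-dihydro-1,2-dioxin-4-yl)methyl]-5-(pent-3-yn-1-yl)-3,6-dihydro-1,2-dioxine (bis-endoperoxide, racemic) | CC#CCCC1=CC(CC2=CCOOC2)OOC1 | intermediate (not isolated)
14 | (2Z,6Z)-7-formyl-5-hydroxy-3-(hydroxymethyl)dodeca-2,6-dien-10-ynal (bis(γ-hydroxy-enal), in equilibrium with its lactols; one of the regioisomeric Kornblum–DeLaMare products, all converge) | O=C/C=C(\CO)CC(O)/C=C(\C=O)CCC#CC | intermediate (not isolated)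
15 | 2-(furan-3-ylmethyl)-4-(pent-3-yn-1-yl)furan | CC#CCCc1coc(Cc2ccoc2)c1 | intermediate
16 | (R)-citronellal [(3R)-3,7-dimethyloct-6-enal] | C[C@H](CCC=C(C)C)CC=O | starting material
17 | (1E,4R)-1-iodo-4,8-dimethylnona-1,7-diene | C[C@H](CCC=C(C)C)C/C=C/I | intermediate
18 | (6R,8E)-9-iodo-2,6-dimethylnon-8-ene-2,3-diol (C-3 epimers) | C[C@H](CCC(O)C(C)(C)O)C/C=C/I | intermediate (not isolated)
19 | (4R,6E)-7-iodo-4-methylhept-6-enal | C[C@H](CCC=O)C/C=C/I | intermediate
20 | (2E,4S,6E)-7-iodo-4-methylhepta-2,6-dienal | C[C@H](/C=C/C=O)C/C=C/I | intermediate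
21 | ethyl 2-(diphenoxyphosphoryl)propanoate (Ando reagent) | CCOC(=O)C(C)P(=O)(Oc1ccccc1)Oc1ccccc1 | starting material
22 | ethyl (2Z,4E,6S,8E)-9-iodo-2,6-dimethylnona-2,4,8-trienoate | CCOC(=O)/C(C)=C\C=C\[C@@H](C)C/C=C/I | intermediate
23 | ethyl (2Z)-3-[(2R,3R)-3-[(2S,4E)-5-iodopent-4-en-2-yl]oxiran-2-yl]-2-methylprop-2-enoate (trans-epoxide; formed together with its (2S,3S)-oxirane diastereomer) | CCOC(=O)/C(C)=C\[C@H]1O[C@@H]1[C@@H](C)C/C=C/I | intermediate (not isolated)
24 | (5S)-5-[(1R,2S,4E)-1-hydroxy-5-iodo-2-methylpent-4-en-1-yl]-3-methylfuran-2(5H)-one (formed together with its (5R,1′S) diastereomer; both have the anti relationship) | CC1=C[C@H](OC1=O)[C@H](O)[C@@H](C)C/C=C/I | intermediate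
25 | (5E)-5-[(2S,4E)-5-iodo-2-methylpent-4-en-1-ylidene]-3-methylfuran-2(5H)-one | CC1=C/C(=C\[C@@H](C)C/C=C/I)OC1=O | intermediate
26 | chlorobis(cyclopentadienyl)[(2E)-5-[5-(furan-3-ylmethyl)furan-3-yl]pent-2-en-2-yl]zirconium | Cl[Zr](C1C=CC=C1)(C1C=CC=C1)/C(C)=C/CCc1coc(Cc2ccoc2)c1 | intermediate (not isolated)
27 | chloro[(2E)-5-[5-(furan-3-ylmethyl)furan-3-yl]pent-2-en-2-yl]zinc | Cl[Zn]/C(C)=C/CCc1coc(Cc2ccoc2)c1 | intermediate (not isolated)
28 | (5E)-5-[(2S,4E,6E)-9-[5-(furan-3-ylmethyl)furan-3-yl]-2,6-dimethylnona-4,6-dien-1-ylidene]-3-methylfuran-2(5H)-one | CC1=C/C(=C\[C@@H](C)C/C=C/C(C)=C/CCc2coc(Cc3ccoc3)c2)OC1=O | target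

**Step count and risk**

Total steps: 12. Longest linear sequence: 7 (steps 6–12, from (R)-citronellal). The west branch is 5 steps (1 or 2 → 3 → 4 → 5 → 12).

The three steps most likely to fail:

Step 5 (twofold photooxygenation to both furans). The risks are competing ene reactions at the skipped CH2 and sluggish [4+2] on the acyclic dienes. The fallback sets out from tetraene 12 and returns at bis-furan 15. Each diene is mono-epoxidised with buffered mCPBA (CH2Cl2, 0 °C) to give 2-ethenyl-2-[(2E)-3-[2-(pent-3-yn-1-yl)oxiran-2-yl]prop-2-en-1-yl]oxirane F1 (regio- and diastereomers all converge). Cu(hfacac)2-catalysed vinyloxirane → 2,5-dihydrofuran ring expansion (toluene, 110–150 °C) then gives 2-[(2,5-dihydrofuran-3-yl)methyl]-4-(pent-3-yn-1-yl)-2,5-dihydrofuran F2, which DDQ (benzene, rt) aromatises to 15.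

Step 8 (IBX dehydrogenation). The risks are moderate yield, over-oxidation and epimerisation at the γ-stereocentre in hot DMSO. The fallback sets out from aldehyde 19 and returns at enal 20. Enamine-catalysed α-selenenylation (N-(phenylseleno)phthalimide, L-prolinamide 10 mol %, CH2Cl2, rt) gives (4S,6E)-7-iodo-4-methyl-2-(phenylselanyl)hept-6-enal F3 (C-2 epimers; C-4 spatially unchanged). NaIO4 (aqueous THF, NaHCO3, 0 °C → rt) oxidises it to the selenoxide, which undergoes syn-elimination to 20 at room temperature.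

Step 11 (anti-dehydration to the E-ylidene). The risk is E1cB leakage that would erode E-selectivity; this step also depends on the selectivity of step 10. The fallback sets out from trienoate 22 and returns at iodide 25, bypassing 23 and 24. Saponification (LiOH, THF/H2O, 0 °C) gives (2Z,4E,6S,8E)-9-iodo-2,6-dimethylnona-2,4,8-trienoic acid F4. Iodolactonisation (I2, NaHCO3, MeCN, 0 °C, dark; 5-exo, anti addition) gives (5S)-5-[(1R,2S,4E)-1,5-diiodo-2-methylpent-4-en-1-yl]-3-methylfuran-2(5H)-one F5 (with its 5R,1′S diastereomer, same anti relationship). DBU (THF, −20 °C) then removes HI by anti-E2, with iodide as a better nucleofuge, to give 25.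

Further compounds
F1 | step 5 | 2-ethenyl-2-[(2E)-3-[2-(pent-3-yn-1-yl)oxiran-2-yl]prop-2-en-1-yl]oxirane (diastereomer mixture) | C=CC1(CO1)C/C=C/C1(CCC#CC)CO1
F2 | step 5 | 2-[(2,5-dihydrofuran-3-yl)methyl]-4-(pent-3-yn-1-yl)-2,5-dihydrofuran (racemic) | CC#CCCC1=CC(CC2=CCOC2)OC1
F3 | step 8 | (4S,6E)-7-iodo-4-methyl-2-(phenylselanyl)hept-6-enal (C-2 epimers) | C[C@H](CC([Se]c1ccccc1)C=O)C/C=C/I
F4 | step 11 | (2Z,4E,6S,8E)-9-iodo-2,6-dimethylnona-2,4,8-trienoic acid | OC(=O)/C(C)=C\C=C\[C@@H](C)C/C=C/I
F5 | step 11 | (5S)-5-[(1R,2S,4E)-1,5-diiodo-2-methylpent-4-en-1-yl]-3-methylfuran-2(5H)-one (with its 5R,1′S diastereomer) | CC1=C[C@H](OC1=O)[C@H](I)[C@@H](C)C/C=C/I
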